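Everything rests on reading hemiketal carbon C2 as a ketone of the open 1,3-diketone and hiding that ketone as C3 of an isocoumarin. The feature exploited is the ring B carboxyl group: it stands ortho to the benzylic CH2, so its oxygen, its carbonyl carbon, two ring B carbons, the benzylic carbon and C2 form a six-membered ring. One palladium/zinc operation joins ring B to a terminal alkyne and adds the carboxylate 6-endo to the carbon that becomes C2. The precursors are a benzyl-protected 2-iodobenzoic acid and a propargyl dithiane carrying ring A, the heptyl chain, masked C4 and C3. Neutral hydrogenolysis and a dynamic salt crystallisation finish the (R)-hemiketal.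

Key step: step 8

Assumption: the cyclic hemiketal is taken to be the resting tautomer of the deprotected diketo acid and to hold its configuration in the crystal and in cold neutral solution. The pseudo-enantiomer in step 12, quinine or quinidine, is chosen so that the (R)-acid gives the less soluble salt.

Design remark: all four phenols are carried as benzyl ethers so that the last bond-breaking step is neutral, because a 2-hydroxychromanone loses water to the chromone under Lewis or Brønsted acid. The resolving base is a tertiary amine, because a primary amine would condense with the open 1,3-diketone to an enaminone.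

Step 1
Reactants: 1 5-heptylbenzene-1,3-diol (5-heptylresorcinol)
Product: 3 2,4-dihydroxy-6-heptylbenzaldehyde, via aryl iminium chloride 2 (not isolated)
Conditions: POCl3, DMF, 0 °C → rt; then ice–H2O
Reagents that add atoms: N,N-dimethylformamide CN(C)C=O; water O
Why: Vilsmeier–Haack formylation: the chloroiminium ion attacks para to one hydroxyl and ortho to the other, next to the heptyl chain and not between the two oxygens, as is the rule for 5-alkylresorcinols, and water hydrolyses iminium salt 2.

Step 2
Reactants: 3 2,4-dihydroxy-6-heptylbenzaldehyde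
Product: 4 2,4-bis(benzyloxy)-6-heptylbenzaldehyde
Conditions: BnBr, K2CO3, DMF, 60 °C
Reagents that add atoms: benzyl bromide BrCc1ccccc1
Why: Williamson ether synthesis: both phenoxides, including the hydrogen-bonded one ortho to the aldehyde once warmed, are benzylated by SN2, and nothing else in 3 reacts under carbonate.

Step 3
Reactants: 4 2,4-bis(benzyloxy)-6-heptylbenzaldehyde; 5 propane-1,3-dithiol
Product: 6 2-[2,4-bis(benzyloxy)-6-heptylphenyl]-1,3-dithiane
Conditions: BF3·OEt2 (cat.), CH2Cl2, 0 °C → rt
Reagents that add atoms: none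
Why: Lewis-acid-catalysed thioacetalisation closes the six-membered dithiane on the aldehyde carbon, and a catalytic charge of BF3·OEt2 at low temperature leaves aryl benzyl ethers intact.

Step 4
Reactants: 6 2-[2,4-bis(benzyloxy)-6-heptylphenyl]-1,3-dithiane; 7 (3-bromoprop-1-yn-1-yl)trimethylsilane
Product: 10 2-[2,4-bis(benzyloxy)-6-heptylphenyl]-2-(prop-2-yn-1-yl)-1,3-dithiane, via 2-lithiodithiane 8 (not isolated), via silylated alkyne 9 (not isolated)
Conditions: n-BuLi, THF, −78 → −20 °C; 7, −78 °C → rt; then MeOH, K2CO3 (cat.), rt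
Reagents that add atoms: none
Why: Corey–Seebach umpolung: the dithiane C2–H is by far the most acidic site of 6, its lithium salt displaces the primary propargylic bromide by SN2 while the silyl cap blocks proton transfer from an alkyne C–H and SN2' attack, and methanolysis of the C–Si bond in the same flask frees the terminal alkyne.

Step 5
Reactants: 11 5-iodobenzene-1,3-diol (5-iodoresorcinol)
Product: 12 1,3-bis(benzyloxy)-5-iodobenzene
Conditions: BnBr, K2CO3, acetone, reflux
Reagents that add atoms: benzyl bromide BrCc1ccccc1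
Why: Williamson ether synthesis on two unhindered phenols, with the aryl iodide inert to carbonate and benzyl bromide.

Step 6
Reactants: 12 1,3-bis(benzyloxy)-5-iodobenzene
Product: 14 2,4-bis(benzyloxy)-6-iodobenzaldehyde, via aryl iminium chloride 13 (not isolated)
Conditions: POCl3, DMF, 0 → 80 °C; then ice–H2O
Reagents that add atoms: N,N-dimethylformamide CN(C)C=O; water O
Why: Vilsmeier–Haack formylation: attack occurs ortho to iodine and para to a benzyloxy group because the site between the two benzyloxy groups is the more crowded, in line with the behaviour of 5-haloresorcinol diethers, and the C–I bond and the benzyl ethers tolerate the reagent.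

Step 7
Reactants: 14 2,4-bis(benzyloxy)-6-iodobenzaldehyde
Product: 15 2,4-bis(benzyloxy)-6-iodobenzoic acid
Conditions: NaClO2, NaH2PO4, 2-methylbut-2-ene, t-BuOH–THF–H2O, rt
Reagents that add atoms: sodium chlorite [Na+].[O-]Cl=O
Why: Pinnick oxidation: chlorous acid adds to the aldehyde and fragments to the acid, while the alkene scavenger removes hypochlorous acid before it can chlorinate the electron-rich ring, and iodide and benzyl ethers are untouched.

Step 8
Reactants: 10 2-[2,4-bis(benzyloxy)-6-heptylphenyl]-2-(prop-2-yn-1-yl)-1,3-dithiane; 15 2,4-bis(benzyloxy)-6-iodobenzoic acid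
Product: 18 6,8-bis(benzyloxy)-3-({2-[2,4-bis(benzyloxy)-6-heptylphenyl]-1,3-dithian-2-yl}methyl)-1H-isochromen-1-one, via alkynylzinc chloride 16 (not isolated), via 2-alkynylbenzoic acid 17 (not isolated)
Conditions: Pd(PPh3)4 (10 mol %), ZnCl2, Et3N, DMF, 100 °C, Ar
Reagents that add atoms: none
Why: Zerovalent palladium inserts into the C–I bond of 15, the alkynylzinc 16 formed from 10 with ZnCl2 and Et3N hands over its alkynyl group, and reductive elimination forges the ring B–C(sp) bond of 17 (a copper-free Sonogashira/Negishi-type alkynylation). The zinc-activated triple bond is then attacked by the neighbouring carboxylate oxygen at its distal carbon and the vinyl–metal bond is protonated; the closest known reaction type is the one-pot coupling–lactonisation of 2-iodobenzoic acids with terminal alkynes to 3-substituted isocoumarins under this catalyst system. The single new ring (O2, C1, C8a, C4a, C4, C3 of the isocoumarin) closes in the 6-endo-dig mode. No stereocentre is formed. The selectivity needed is 6-endo over 5-exo closure, and it is secured by the absence of copper, by the alkyl rather than aryl substituent on the alkyne, by the ortho carboxyl group that polarises the triple bond towards its distal carbon, and by both benzyloxy groups lying meta to the alkyne so that they cannot reverse this polarisation. The thioacetal holds C4 at the ketone oxidation level without acidifying the propargylic CH2, so Et3N at 100 °C has no path to an allene.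

Step 9
Reactants: 18 6,8-bis(benzyloxy)-3-({2-[2,4-bis(benzyloxy)-6-heptylphenyl]-1,3-dithian-2-yl}methyl)-1H-isochromen-1-one
Product: 19 6,8-bis(benzyloxy)-3-{2-[2,4-bis(benzyloxy)-6-heptylphenyl]-2-oxoethyl}-1H-isochromen-1-one
Conditions: MeI, CaCO3, aq. MeCN–THF, 45 °C
Reagents that add atoms: water O
Why: Alkylative thioacetal hydrolysis: S-methylation turns sulfur into a leaving group, the aryl-stabilised thionium ion is trapped by water, and the buffered, non-oxidising medium spares the electron-rich rings, the benzyl ethers and the enol lactone.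

Step 10
Reactants: 19 6,8-bis(benzyloxy)-3-{2-[2,4-bis(benzyloxy)-6-heptylphenyl]-2-oxoethyl}-1H-isochromen-1-one
Product: 20 2,4-bis(benzyloxy)-6-{4-[2,4-bis(benzyloxy)-6-heptylphenyl]-2,4-dioxobutyl}benzoic acid
Conditions: LiOH, THF–H2O, 0 °C → rt; then cold 1 M HCl to pH 4
Reagents that add atoms: lithium hydroxide [Li+].[OH-]
Why: Saponification of an enol lactone: hydroxide adds to the lactone carbonyl and expels the enolate of a 1,3-diketone, a far better leaving group than an alkoxide, the carboxylate–diketonate dianion resists retro-Claisen cleavage and cannot undergo Claisen ring closure, and acidification only to pH 4 in the cold avoids relactonisation.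

Step 11
Reactants: 20 2,4-bis(benzyloxy)-6-{4-[2,4-bis(benzyloxy)-6-heptylphenyl]-2,4-dioxobutyl}benzoic acid
Product: 22 racemic 2-[(5-heptyl-2,7-dihydroxy-4-oxo-3,4-dihydro-2H-chromen-2-yl)methyl]-4,6-dihydroxybenzoic acid, via open-chain diketo acid 21 (not isolated)
Conditions: H2 (1 atm), 10% Pd/C, EtOAc–THF, rt
Reagents that add atoms: none
Why: Catalytic hydrogenolysis cleaves the four aryl benzyl ethers under neutral, alcohol-free conditions, and in 21 the ring A phenol ortho to the C4 ketone adds to the C2 ketone (6-exo-trig hemiketalisation) without facial bias, so C2 arises racemic with no acid present to dehydrate the hemiketal and no alcohol to turn it into a mixed ketal.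

Step 12
Reactants: 22 racemic 2-[(5-heptyl-2,7-dihydroxy-4-oxo-3,4-dihydro-2H-chromen-2-yl)methyl]-4,6-dihydroxybenzoic acid; 23 quinine or quinidine, whichever leads to the crystalline 2R salt
Product: 24 quininium or quinidinium 2-{[(2R)-5-heptyl-2,7-dihydroxy-4-oxo-3,4-dihydro-2H-chromen-2-yl]methyl}-4,6-dihydroxybenzoate (crystalline 1:1 salt)
Conditions: 23 (1 equiv), MeCN, slurry, temperature cycling 20–45 °C, then 5 °C, filtration
Reagents that add atoms: none
Why: Proposed new method: in solution the enantiomers of 22 interconvert through achiral open-chain 21 (ring–chain tautomerism, speeded by the basic quinuclidine nitrogen), the two diastereomeric salts of 23 differ in solubility, and steady removal of the less soluble one as crystals drains the whole equilibrium into it, so that the lattice of the chosen alkaloid's salt sets C2 as R; the closest known reaction types are the crystallisation-induced diastereomer transformation of enolisable keto acids as alkaloid salts and the crystallisation of one anomer from a mutarotating sugar, neither of which has been shown on a 2-hydroxychromanone.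

Step 13
Reactants: 24 quininium or quinidinium (2R)-carboxylate salt
Product: 25 2-{[(2R)-5-heptyl-2,7-dihydroxy-4-oxo-3,4-dihydro-2H-chromen-2-yl]methyl}-4,6-dihydroxybenzoic acid (target)
Conditions: EtOAc / cold 0.1 M HCl, 0 °C, short contact; NaOH on the aqueous layer returns 23
Reagents that add atoms: none
Why: Salt breaking by proton transfer: the cold dilute acid protonates the carboxylate and carries the alkaloid into water, and because ring opening to 21 is the only path that can scramble C2 and is slow at 0 °C without base, the R configuration fixed in the crystal should pass unchanged into 25, which is dried and kept cold as a solid.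

Compound list
1 | 5-heptylbenzene-1,3-diol | CCCCCCCc1cc(O)cc(O)c1 | starting material
2 | [(2,4-dihydroxy-6-heptylphenyl)methylidene]dimethyliminium chloride | CCCCCCCc1cc(O)cc(O)c1C=[N+](C)C.[Cl-] | intermediate
3 | 2,4-dihydroxy-6-heptylbenzaldehyde | CCCCCCCc1cc(O)cc(O)c1C=O | intermediate
4 | 2,4-bis(benzyloxy)-6-heptylbenzaldehyde | CCCCCCCc1cc(OCc2ccccc2)cc(OCc2ccccc2)c1C=O | intermediate
5 | propane-1,3-dithiol | SCCCS | starting material
6 | 2-[2,4-bis(benzyloxy)-6-heptylphenyl]-1,3-dithiane | CCCCCCCc1cc(OCc2ccccc2)cc(OCc2ccccc2)c1C1SCCCS1 | intermediate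
7 | (3-bromoprop-1-yn-1-yl)trimethylsilane | C[Si](C)(C)C#CCBr | starting material
8 | 2-[2,4-bis(benzyloxy)-6-heptylphenyl]-2-lithio-1,3-dithiane | CCCCCCCc1cc(OCc2ccccc2)cc(OCc2ccccc2)c1C1([Li])SCCCS1 | intermediate
9 | (3-{2-[2,4-bis(benzyloxy)-6-heptylphenyl]-1,3-dithian-2-yl}prop-1-yn-1-yl)trimethylsilane | CCCCCCCc1cc(OCc2ccccc2)cc(OCc2ccccc2)c1C1(CC#C[Si](C)(C)C)SCCCS1 | intermediate
10 | 2-[2,4-bis(benzyloxy)-6-heptylphenyl]-2-(prop-2-yn-1-yl)-1,3-dithiane | CCCCCCCc1cc(OCc2ccccc2)cc(OCc2ccccc2)c1C1(CC#C)SCCCS1 | intermediate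
11 | 5-iodobenzene-1,3-diol | Oc1cc(O)cc(I)c1 | starting material
12 | 1,3-bis(benzyloxy)-5-iodobenzene | Ic1cc(OCc2ccccc2)cc(OCc2ccccc2)c1 | intermediate
13 | {[2,4-bis(benzyloxy)-6-iodophenyl]methylidene}dimethyliminium chloride | C[N+](C)=Cc1c(I)cc(OCc2ccccc2)cc1OCc1ccccc1.[Cl-] | intermediate
14 | 2,4-bis(benzyloxy)-6-iodobenzaldehyde | O=Cc1c(I)cc(OCc2ccccc2)cc1OCc1ccccc1 | intermediate
15 | 2,4-bis(benzyloxy)-6-iodobenzoic acid | OC(=O)c1c(I)cc(OCc2ccccc2)cc1OCc1ccccc1 | intermediate
16 | (3-{2-[2,4-bis(benzyloxy)-6-heptylphenyl]-1,3-dithian-2-yl}prop-1-yn-1-yl)zinc chloride | CCCCCCCc1cc(OCc2ccccc2)cc(OCc2ccccc2)c1C1(CC#C[Zn]Cl)SCCCS1 | intermediate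
17 | 2,4-bis(benzyloxy)-6-(3-{2-[2,4-bis(benzyloxy)-6-heptylphenyl]-1,3-dithian-2-yl}prop-1-yn-1-yl)benzoic acid | CCCCCCCc1cc(OCc2ccccc2)cc(OCc2ccccc2)c1C1(CC#Cc2cc(OCc3ccccc3)cc(OCc3ccccc3)c2C(=O)O)SCCCS1 | intermediate
18 | 6,8-bis(benzyloxy)-3-({2-[2,4-bis(benzyloxy)-6-heptylphenyl]-1,3-dithian-2-yl}methyl)-1H-isochromen-1-one | CCCCCCCc1cc(OCc2ccccc2)cc(OCc2ccccc2)c1C1(CC2=Cc3cc(OCc4ccccc4)cc(OCc4ccccc4)c3C(=O)O2)SCCCS1 | intermediate
19 | 6,8-bis(benzyloxy)-3-{2-[2,4-bis(benzyloxy)-6-heptylphenyl]-2-oxoethyl}-1H-isochromen-1-one | CCCCCCCc1cc(OCc2ccccc2)cc(OCc2ccccc2)c1C(=O)CC1=Cc2cc(OCc3ccccc3)cc(OCc3ccccc3)c2C(=O)O1 | intermediate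
20 | 2,4-bis(benzyloxy)-6-{4-[2,4-bis(benzyloxy)-6-heptylphenyl]-2,4-dioxobutyl}benzoic acid | CCCCCCCc1cc(OCc2ccccc2)cc(OCc2ccccc2)c1C(=O)CC(=O)Cc1cc(OCc2ccccc2)cc(OCc2ccccc2)c1C(=O)O | intermediate
21 | 2-[4-(2-heptyl-4,6-dihydroxyphenyl)-2,4-dioxobutyl]-4,6-dihydroxybenzoic acid | CCCCCCCc1cc(O)cc(O)c1C(=O)CC(=O)Cc1cc(O)cc(O)c1C(=O)O | intermediate
22 | racemic 2-[(5-heptyl-2,7-dihydroxy-4-oxo-3,4-dihydro-2H-chromen-2-yl)methyl]-4,6-dihydroxybenzoic acid | CCCCCCCc1cc(O)cc2c1C(=O)CC(O)(Cc1cc(O)cc(O)c1C(=O)O)O2 | intermediate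
23 | quinine or quinidine, (5-ethenyl-1-azabicyclo[2.2.2]octan-2-yl)(6-methoxyquinolin-4-yl)methanol (hand of the alkaloid not drawn here or in 24) | COC1=CC2=C(C=CN=C2C=C1)C(C3CC4CCN3CC4C=C)O | starting material
24 | quininium or quinidinium 2-{[(2R)-5-heptyl-2,7-dihydroxy-4-oxo-3,4-dihydro-2H-chromen-2-yl]methyl}-4,6-dihydroxybenzoate | CCCCCCCc1cc(O)cc2c1C(=O)C[C@@](O)(Cc1cc(O)cc(O)c1C(=O)[O-])O2.COC1=CC2=C(C=CN=C2C=C1)C(C3CC4CC[NH+]3CC4C=C)O | intermediate
25 | 2-{[(2R)-5-heptyl-2,7-dihydroxy-4-oxo-3,4-dihydro-2H-chromen-2-yl]methyl}-4,6-dihydroxybenzoic acid | CCCCCCCc1cc(O)cc2c1C(=O)C[C@@](O)(Cc1cc(O)cc(O)c1C(=O)O)O2 | target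

Total step count: 13
Longest linear sequence: 10 steps (steps 1–4, then 8–13); the ring B branch (steps 5–7) joins at step 8.

Steps most likely to fail

1. Step 12 (the labelled step). The salt may refuse to crystallise. Both diastereomeric salts may co-crystallise. Epimerisation may be too slow to feed the growing crystal, or slow loss of water may erode the material in the mother liquor. The fallback uses known chemistry, sets out from 22 and comes back at 25. Racemic 22 is separated by preparative enantioselective chromatography on an immobilised polysaccharide carbamate phase, with a cold, alcohol-free, weakly acidified eluent. The R fraction is evaporated cold to give 25 directly. The S fraction is left in solution until it has racemised through 21 and is then re-injected. This fallback makes no new compound (F0).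

2. Step 8. Thioacetal sulfur may bind zerovalent palladium and stall the coupling. The electron-rich acid may lose CO2 at 100 °C. The lactonisation may drift towards 5-exo closure. The fallback sets out from 6 and 15 and comes back at 18. It makes the ring B–benzylic bond by ketone α-arylation and brings in the C2 oxygen with an epoxide, so no alkyne has to be activated. Lithiated 8, made from 6 as in step 4, opens racemic 2-methyloxirane at its CH2 (THF–DMPU, −78 → 0 °C) to racemic 1-{2-[2,4-bis(benzyloxy)-6-heptylphenyl]-1,3-dithian-2-yl}propan-2-ol F1. Parikh–Doering oxidation (SO3·pyridine, DMSO, Et3N), which spares thioacetals, gives 1-{2-[2,4-bis(benzyloxy)-6-heptylphenyl]-1,3-dithian-2-yl}propan-2-one F2. Acid 15 is esterified (MeI, K2CO3, DMF) to methyl 2,4-bis(benzyloxy)-6-iodobenzoate F3. Palladium-catalysed α-arylation of F2 at its unhindered methyl group with F3 (Pd2(dba)3, Xantphos, Cs2CO3, dioxane, 90 °C) should give methyl 2,4-bis(benzyloxy)-6-(3-{2-[2,4-bis(benzyloxy)-6-heptylphenyl]-1,3-dithian-2-yl}-2-oxopropyl)benzoate F4. Its enol displaces methanol on warming with catalytic p-TsOH in toluene and closes 18.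

3. Step 4. Metalation of the crowded, electron-rich aryl dithiane may be incomplete. Metalation may compete at an OCH2Ph group and be followed by Wittig rearrangement. Alkylation of the congested carbanion may be sluggish. The fallback sets out from 4 and comes back at 19. Normal-polarity addition replaces the umpolung, and C4 travels as a protected carbinol, which also takes sulfur out of the coupling. Barbier propargylation of 4 (3-bromoprop-1-yne, Zn dust, THF–aq. NH4Cl) gives racemic 1-[2,4-bis(benzyloxy)-6-heptylphenyl]but-3-yn-1-ol F5. TBSOTf and 2,6-lutidine (CH2Cl2, −78 °C) give its tert-butyldimethylsilyl ether F6. Coupling of F6 with 15 under the conditions of step 8 gives 6,8-bis(benzyloxy)-3-{2-[2,4-bis(benzyloxy)-6-heptylphenyl]-2-[(tert-butyldimethylsilyl)oxy]ethyl}-1H-isochromen-1-one F7. TBAF buffered with AcOH frees 6,8-bis(benzyloxy)-3-{2-[2,4-bis(benzyloxy)-6-heptylphenyl]-2-hydroxyethyl}-1H-isochromen-1-one F8. Dess–Martin oxidation erases the temporary stereocentre and delivers 19.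

Further compounds
F0 | step 12 | none | none
F1 | step 8 | racemic 1-{2-[2,4-bis(benzyloxy)-6-heptylphenyl]-1,3-dithian-2-yl}propan-2-ol | CCCCCCCc1cc(OCc2ccccc2)cc(OCc2ccccc2)c1C1(CC(C)O)SCCCS1
F2 | step 8 | 1-{2-[2,4-bis(benzyloxy)-6-heptylphenyl]-1,3-dithian-2-yl}propan-2-one | CCCCCCCc1cc(OCc2ccccc2)cc(OCc2ccccc2)c1C1(CC(C)=O)SCCCS1
F3 | step 8 | methyl 2,4-bis(benzyloxy)-6-iodobenzoate | COC(=O)c1c(I)cc(OCc2ccccc2)cc1OCc1ccccc1
F4 | step 8 | methyl 2,4-bis(benzyloxy)-6-(3-{2-[2,4-bis(benzyloxy)-6-heptylphenyl]-1,3-dithian-2-yl}-2-oxopropyl)benzoate | CCCCCCCc1cc(OCc2ccccc2)cc(OCc2ccccc2)c1C1(CC(=O)Cc2cc(OCc3ccccc3)cc(OCc3ccccc3)c2C(=O)OC)SCCCS1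
F5 | step 4 | racemic 1-[2,4-bis(benzyloxy)-6-heptylphenyl]but-3-yn-1-ol | CCCCCCCc1cc(OCc2ccccc2)cc(OCc2ccccc2)c1C(O)CC#C
F6 | step 4 | racemic {1-[2,4-bis(benzyloxy)-6-heptylphenyl]but-3-yn-1-yl}oxy(tert-butyl)dimethylsilane | CCCCCCCc1cc(OCc2ccccc2)cc(OCc2ccccc2)c1C(CC#C)O[Si](C)(C)C(C)(C)C
F7 | step 4 | racemic 6,8-bis(benzyloxy)-3-{2-[2,4-bis(benzyloxy)-6-heptylphenyl]-2-[(tert-butyldimethylsilyl)oxy]ethyl}-1H-isochromen-1-one | CCCCCCCc1cc(OCc2ccccc2)cc(OCc2ccccc2)c1C(CC1=Cc2cc(OCc3ccccc3)cc(OCc3ccccc3)c2C(=O)O1)O[Si](C)(C)C(C)(C)C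
F8 | step 4 | racemic 6,8-bis(benzyloxy)-3-{2-[2,4-bis(benzyloxy)-6-heptylphenyl]-2-hydroxyethyl}-1H-isochromen-1-one | CCCCCCCc1cc(OCc2ccccc2)cc(OCc2ccccc2)c1C(O)CC1=Cc2cc(OCc3ccccc3)cc(OCc3ccccc3)c2C(=O)O1
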